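## The problem

Compound 17 (CNP0197133.1) is a tetrahydrofuran lignan: ring atoms O1, C2 (guaiacyl), C3 (CH2OH), C4 and C5 (CH2), with C4 carrying an exocyclic carbinol carbon, here called C6, that bears the catechol ring. The two aryl halves are joined through a four-carbon, oxygen-rich core and not through a fused system, so the ring has to be built with three contiguous stereocentres. These are C2 (S), C3 (R) and C4 (S), all-trans (2,3-trans, 3,4-trans, hence 2,4-cis); the fourth, C6 (R), lies outside the ring. C2 is a benzylic ether carbon with no acidifying neighbour, so it cannot be repaired after ring closure and must carry the absolute configuration. C3 and C4 become epimerisable once they are α to an ester and an aryl ketone, and the all-trans array is the thermodynamic one; C6 sits where 1,2-induction from C4 is not dependable and needs a reagent-controlled reduction. The free catechol is oxidised in air under base, and the p-hydroxybenzylic alcohol at C6 and the benzylic C2–O1 bond ionise in acid and are at risk under forcing hydrogenolysis, so the phenols must stay masked until a last, neutral step. A free C3 hydroxymethyl beside a C6 ketone would close to a cis-fused bicyclic hemiketal and pull C4 the wrong way, which fixes the order of the late redox steps. The enabling feature is that O1–C5–C4 with its one-carbon branch C6 is the skeleton of a vinyl epoxide carrying the catechol ring on the inner alkene carbon, while C2–C3, with the hydroxymethyl read as a malonate, is an arylidene malonate of vanillin. An annulation forming O1–C2 and C3–C4 therefore puts every carbon of 17 in place at once.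

## Retrosynthesis

**17 from 16.** Only the three aryl O–benzyl bonds are cut. Benzyl is the one phenol mask that survives cross-coupling, hot chloride, methoxide, osmium/periodate, borane and aluminium hydride and still leaves under neutral conditions. No alkyl benzyl ether is present in 16, so the hydrogenolysis can be short enough to spare the two benzylic C–O bonds.

**16 from 15 from 14.** The C3 hydroxymethyl is traced back to a methyl ester and the C6 carbinol to an aryl ketone. The ketone of keto ester 14 is reduced first, while C3 is still an ester. This removes the need to protect a primary alcohol, the hemiketal problem cannot arise, and the trans hydroxy ester 15 cannot lactonise. The forward reactions are a reagent-controlled ketone reduction that must override any bias from C4, and a plain ester reduction.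

**14 from 12.** The C6=O bond is traced back to C6=CH2. The 1-arylvinyl group of 12 is exactly what the annulation delivers, so the ketone costs one oxidative cleavage. That cleavage must leave three electron-rich arenes alone, which favours osmium/periodate over ozone.

**12 from 11 from 9.** C3–H is traced back to C3–CO2Me. The second ester of diester 9 is what makes the acceptor reactive. Its removal gives 11 as a C3 epimer mixture. Because the C2 and C4 substituents are cis, the remaining ester has only one comfortable position, trans to both, so methoxide equilibration should give 12.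

**9 from 5 and 8.** O1–C2 and C3–C4 are cut. Cutting only O1–C2 or only C4–C5 leaves an open chain whose stereocentres must all be made by acyclic control. This double cut instead splits the molecule into its two aromatic halves, each one to three steps from catalogue compounds. Neither partner needs a stereocentre: racemic epoxide 5 suffices because its stereocentre is erased on ionisation. The forward reaction must control the allyl face with a chiral ligand, close the ring 2,4-cis, and deliver C2 in one absolute sense.

**8 from 6 and 7.** The C2=C3 bond is cut by a Knoevenagel condensation of O-benzylvanillin 6 with dimethyl malonate 7.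

**5 from 4 from 3 from 1 and 2.** The oxirane is opened to enal 4 and a sulfonium methylide, the aldehyde is traced to allylic alcohol 3, and the aryl–alkene bond of 3 is cut to boronic acid 1 and 2-bromoallyl alcohol 2. The aryl group is thereby coupled to a three-carbon unit that already holds the alkene and the oxygen. This is shorter than methylenating, reducing and re-oxidising an arylacetic ester.

## Roads not taken

**Alternative 1:** The cut is C4–C5. The key-step product A1 is the benzyl-protected tetrahydrofuran with a free C6 hydroxyl. Its precursor A2 is an N-acyloxyphthalimide in which the C2 oxygen carries CH2CO2N(phthaloyl) and C3 carries a benzyloxymethyl group and an (E)-styryl arm ending in the protected catechol.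
- Forward step: fac-Ir(ppy)3 under visible light reduces the ester of A2; CO2 and phthalimide leave; the alkoxymethyl radical closes 5-exo onto the styrene; the benzylic radical is oxidised to the cation and water adds, giving A1.
- Merits: ring closure and C6 oxygenation happen in one step. C4 should follow C3 through a chair-like transition state. C2 and C3 could come from an auxiliary-controlled anti aldol, so the absolute configuration would rest on stoichiometric, predictable chemistry. In this respect it is surer than the chosen annulation.
- Weak points: C6 forms by water capture of a planar, donor-stabilised cation with no facial control, so A1 is an epimer mixture. It would then need oxidation and a reagent-controlled reduction, the same problem as at 14 but reached later. The cation may also lose a proton or be captured by the neighbouring benzyloxymethyl oxygen. Making A2 requires O-alkylating a hindered benzylic alkoxide, and the end-game must cleave an alkyl benzyl ether beside the sensitive C6 alcohol.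
- Comparison: the chosen plan offers two-fragment convergence, catalytic asymmetric induction and thermodynamic correction of C3 and C4. Its cost is an untested substrate pairing in the ring-forming step.

**Alternative 2:** The cuts are O1–C2 and the bond from C3 to its ester carbon. The key-step product A3 is a 2-aryl-4,5-dihydrofuran-3-carboxylate. Its precursor A4 is a homopropargylic primary alcohol with the guaiacyl ring on the alkyne and a silylated C6 carbinol on C4.
- Forward step: PdCl2(MeCN)2 (divalent palladium), p-benzoquinone, CO and MeOH. The C5 hydroxyl attacks the activated alkyne 5-endo-dig and the vinylpalladium is methoxycarbonylated.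
- Merits: C4 and C6 are set before ring closure by well-understood acyclic chemistry, so no late ketone reduction on a chiral substrate is needed. Here it is better than the chosen plan. The C3 carbon arrives in the ring-forming step.
- Weak points: C2 and C3 are flat in A3. Hydrogenating this tetrasubstituted push–pull alkene anti to the C4 side chain would give the all-cis ring, so a C3 epimerisation must follow. Such an alkene is hard to reduce without endangering the benzylic C2–O1 bond. The aryl silyl ethers would not survive the base needed for the epimerisation.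
- Comparison: the chosen plan forms C2 directly at the right oxidation level and needs no alkene reduction. Its cost is a reagent-controlled reduction at C6.

**Alternative 3:** The cut is O1–C2 alone. The key-step product A5 is the 2,3-trans-3,4-trans tetrahydrofuran with free guaiacol. Its precursor A6 is an open-chain seco-lignan diol with a free guaiacol, a silylated C6 carbinol and a benzylated catechol.
- Forward step: Ag2O (or DDQ) oxidises the phenol of A6 to its p-quinone methide, and the primary hydroxyl of the future C5 adds to the benzylic carbon.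
- Merits: this is the mildest ring closure of the four. C2 forms last with a preference for 2,3-trans, the guaiacol is already free, and the end-game is short. In these respects it is as good as or better than the chosen plan.
- Weak points: A6 holds C3, C4 and C6 as three contiguous acyclic stereocentres and four differently treated oxygens, so the stereochemical problem is moved into a long linear prelude. The quinone methide can also tautomerise to a styrene or be trapped intermolecularly. DDQ could attack the other electron-rich benzylic position.
- Comparison: the chosen plan has no acyclic stereocontrol at all, a short convergent assembly, and a thermodynamic funnel for C3 and C4.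

Key step: step 5

Assumption (chemistry): the sense of induction of the bisphosphine on a π-allyl carrying an aryl group at its central carbon cannot be taken over safely from unsubstituted vinyl epoxides. The (S,S)-ligand is written in step 5; its mirror image is used if the first run shows the opposite sense.

Assumption (supply): boronic acid 1 and bromo alcohol 2 are treated as catalogue compounds.

## Route

Step 1
Reactants: 1 [3,4-bis(benzyloxy)phenyl]boronic acid; 2 2-bromoprop-2-en-1-ol
Product: 3 2-[3,4-bis(benzyloxy)phenyl]prop-2-en-1-ol
Conditions: Pd(PPh3)4 (3 mol %), K2CO3, toluene/EtOH/H2O, 80 °C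
Reagents that add atoms: none
Why: Suzuki–Miyaura coupling of an alkenyl bromide with an arylboronic acid; the free allylic hydroxyl is tolerated and the aryl group ends on the inner alkene carbon because that is where the bromine sits.

Step 2
Reactants: 3 2-[3,4-bis(benzyloxy)phenyl]prop-2-en-1-ol
Product: 4 2-[3,4-bis(benzyloxy)phenyl]prop-2-enal
Conditions: MnO2 (activated, excess), CH2Cl2, rt
Reagents that add atoms: none
Why: Allylic oxidation on activated MnO2 stops at the aldehyde under neutral heterogeneous conditions; the polymerisation-prone 2-arylacrolein is obtained by filtration and should be taken on at once.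

Step 3
Reactants: 4 2-[3,4-bis(benzyloxy)phenyl]prop-2-enal
Product: 5 racemic 2-{1-[3,4-bis(benzyloxy)phenyl]ethenyl}oxirane
Conditions: Me3S+ I−, NaH, DMSO/THF, 0 °C
Reagents that add atoms: trimethylsulfonium iodide, C[S+](C)C.[I-]
Why: Corey–Chaykovsky epoxidation: the unstabilised sulfonium methylide adds 1,2 to the enal and the betaine closes irreversibly to the oxirane, whereas a sulfoxonium ylide would cyclopropanate. The racemate is all that is needed because this stereocentre is erased when palladium ionises the epoxide.

Step 4
Reactants: 6 4-(benzyloxy)-3-methoxybenzaldehyde; 7 dimethyl malonate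
Product: 8 dimethyl 2-[4-(benzyloxy)-3-methoxybenzylidene]malonate
Conditions: piperidine (cat.), AcOH (cat.), toluene, reflux, Dean–Stark trap
Reagents that add atoms: none
Why: Knoevenagel condensation driven by azeotropic removal of water; the two ester groups are identical, so no alkene geometry arises.

Step 5
Reactants: 5 racemic 2-{1-[3,4-bis(benzyloxy)phenyl]ethenyl}oxirane (1.5 equiv); 8 dimethyl 2-[4-(benzyloxy)-3-methoxybenzylidene]malonate
Product: 9 dimethyl (2R,4S)-2-[4-(benzyloxy)-3-methoxyphenyl]-4-{1-[3,4-bis(benzyloxy)phenyl]ethenyl}oxolane-3,3-dicarboxylate (2,4-cis)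
Conditions: Pd2(dba)3·CHCl3 (2.5 mol %), (S,S)-DACH-phenyl bisphosphine [N,N'-((1S,2S)-cyclohexane-1,2-diyl)bis(2-(diphenylphosphanyl)benzamide)] (7.5 mol %), THF, 25–40 °C
Reagents that add atoms: none
Why: Zerovalent palladium ionises the allylic C–O bond of 5 with release of ring strain to a zwitterionic 2-aryl-π-allylpalladium alkoxide; the alkoxide adds reversibly to the benzylidene carbon of 8 (oxa-Michael, O1–C2) and the malonate carbanion then attacks the substituted allyl terminus on the face opposite to palladium (C3–C4). The closest known reaction type is the palladium-catalysed formal [3+2] cycloaddition of butadiene monoxide with arylidene malononitriles, nitroalkenes and enones, which has enantioselective forms; new here are the aryl group on the central allyl carbon and the malonate acceptor. The tetrahydrofuran closes by a 5-exo intramolecular allylic alkylation, and attack on the CH2 terminus would need a seven-membered ring and should not compete. C4 is set by the chiral bisphosphine: the π-allyl complexes from the two enantiomers of 5 interconvert by η3–η1–η3 slippage through the unsubstituted CH2 terminus, so the racemate is funnelled through the complex that the ligand pocket favours. C2 is set relative to C4 in the ring closure: because the oxa-Michael step is reversible, the two C2-epimeric adducts exchange, and the one that closes through an envelope with the aryl group and the allyl unit both pseudo-equatorial should react faster, giving the 2,4-cis ring. The step needs trapping of the zwitterion to outrun its isomerisation to an unsaturated carbonyl compound, and it needs high diastereoselectivity because only C2 is carried unchanged to 17. Two ester groups on the acceptor, an excess of 5 and chromatographic removal of any 2,4-trans isomer at this stage are meant to secure this.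

Step 6
Reactants: 9 dimethyl (2R,4S)-2-[4-(benzyloxy)-3-methoxyphenyl]-4-{1-[3,4-bis(benzyloxy)phenyl]ethenyl}oxolane-3,3-dicarboxylate
Product: 11 methyl (2S,4R)-2-[4-(benzyloxy)-3-methoxyphenyl]-4-{1-[3,4-bis(benzyloxy)phenyl]ethenyl}oxolane-3-carboxylate as a mixture of C3 epimers, via lithium carboxylate half-ester 10 (not isolated)
Conditions: LiCl, H2O, DMSO, 150 °C
Reagents that add atoms: none
Why: Krapcho dealkoxycarbonylation: chloride attacks one ester methyl group (SN2), the carboxylate loses CO2 through the enolate of the remaining ester, and water protonates C3. The protonation is not expected to be selective, which does not matter because step 7 equilibrates C3.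

Step 7
Reactants: 11 methyl (2S,4R)-2-[4-(benzyloxy)-3-methoxyphenyl]-4-{1-[3,4-bis(benzyloxy)phenyl]ethenyl}oxolane-3-carboxylate (C3 epimers)
Product: 12 methyl (2S,3S,4R)-2-[4-(benzyloxy)-3-methoxyphenyl]-4-{1-[3,4-bis(benzyloxy)phenyl]ethenyl}oxolane-3-carboxylate (2,3-trans-3,4-trans)
Conditions: NaOMe, MeOH/THF, 50 °C
Reagents that add atoms: none
Why: Epimerisation through the ester enolate under thermodynamic control: with the C2 and C4 substituents cis to each other, the ester is trans to both only in the (3S) isomer. Ring opening by loss of the C2 alkoxide from the enolate would be the reverse of a 5-endo-trig closure and should be slow.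

Step 8
Reactants: 12 methyl (2S,3S,4R)-2-[4-(benzyloxy)-3-methoxyphenyl]-4-{1-[3,4-bis(benzyloxy)phenyl]ethenyl}oxolane-3-carboxylate
Product: 14 methyl (2S,3S,4S)-2-[4-(benzyloxy)-3-methoxyphenyl]-4-[3,4-bis(benzyloxy)benzoyl]oxolane-3-carboxylate, via vicinal diol 13 (not isolated)
Conditions: OsO4 (2 mol %), NaIO4, 2,6-lutidine, dioxane/H2O, rt
Reagents that add atoms: osmium tetroxide, O=[Os](=O)(=O)=O (delivers the ketone oxygen and is regenerated by sodium periodate, [Na+].[O-]I(=O)(=O)=O)
Why: Lemieux–Johnson oxidation: osmium tetroxide dihydroxylates the only alkene and periodate cleaves the diol to the aryl ketone and formaldehyde, and unlike ozone this reagent pair leaves the three electron-rich arenes alone. C4 is now epimerisable but already holds the thermodynamically preferred all-trans arrangement.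

Step 9
Reactants: 14 methyl (2S,3S,4S)-2-[4-(benzyloxy)-3-methoxyphenyl]-4-[3,4-bis(benzyloxy)benzoyl]oxolane-3-carboxylate
Product: 15 methyl (2S,3S,4S)-2-[4-(benzyloxy)-3-methoxyphenyl]-4-{(R)-[3,4-bis(benzyloxy)phenyl](hydroxy)methyl}oxolane-3-carboxylate
Conditions: 1-methyl-3,3-diphenyltetrahydro-1H,3H-pyrrolo[1,2-c][1,3,2]oxazaborole (20 mol %; whichever enantiomer gives the (R)-carbinol), BH3·SMe2, THF, −20 °C; then MeOH, aqueous work-up
Reagents that add atoms: none
Why: Corey–Bakshi–Shibata reduction under reagent control: the oxazaborolidine–borane complex binds the ketone anti to the aryl group and, by analogy with aryl alkyl ketones, the catalyst enantiomer should decide the configuration of the carbinol. The methyl ester is not reduced at this temperature and the trans hydroxy ester cannot lactonise.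

Step 10
Reactants: 15 methyl (2S,3S,4S)-2-[4-(benzyloxy)-3-methoxyphenyl]-4-{(R)-[3,4-bis(benzyloxy)phenyl](hydroxy)methyl}oxolane-3-carboxylate
Product: 16 (R)-[3,4-bis(benzyloxy)phenyl]{(3S,4R,5S)-5-[4-(benzyloxy)-3-methoxyphenyl]-4-(hydroxymethyl)oxolan-3-yl}methanol
Conditions: LiAlH4, THF, 0 °C; aq. potassium sodium tartrate
Reagents that add atoms: none
Why: Hydride reduction of the methyl ester to the primary alcohol; aryl benzyl ethers are inert, and the aluminate-bound aldehyde stage is reduced faster than it could enolise, so C3 is not disturbed.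

Step 11
Reactants: 16 (R)-[3,4-bis(benzyloxy)phenyl]{(3S,4R,5S)-5-[4-(benzyloxy)-3-methoxyphenyl]-4-(hydroxymethyl)oxolan-3-yl}methanol
Product: 17 4-{(R)-hydroxy[(3S,4R,5S)-5-(4-hydroxy-3-methoxyphenyl)-4-(hydroxymethyl)oxolan-3-yl]methyl}benzene-1,2-diol (CNP0197133.1)
Conditions: H2 (1 atm), Pd/C (10 %), EtOAc/MeOH, rt
Reagents that add atoms: none
Why: Hydrogenolysis of three aryl benzyl ethers, which is fast on palladium under neutral conditions. The secondary benzylic alcohol and the benzylic ring ether are cleaved much more slowly without acid, so the reaction is stopped once three equivalents of hydrogen are taken up.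

## Compound list

1 | [3,4-bis(benzyloxy)phenyl]boronic acid | OB(O)c1ccc(OCc2ccccc2)c(OCc2ccccc2)c1 | starting material
2 | 2-bromoprop-2-en-1-ol | C=C(Br)CO | starting material
3 | 2-[3,4-bis(benzyloxy)phenyl]prop-2-en-1-ol | C=C(CO)c1ccc(OCc2ccccc2)c(OCc2ccccc2)c1 | intermediate
4 | 2-[3,4-bis(benzyloxy)phenyl]prop-2-enal | C=C(C=O)c1ccc(OCc2ccccc2)c(OCc2ccccc2)c1 | intermediate
5 | racemic 2-{1-[3,4-bis(benzyloxy)phenyl]ethenyl}oxirane | C=C(C1CO1)c1ccc(OCc2ccccc2)c(OCc2ccccc2)c1 | intermediate
6 | 4-(benzyloxy)-3-methoxybenzaldehyde | COc1cc(C=O)ccc1OCc1ccccc1 | starting material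
7 | dimethyl malonate | COC(=O)CC(=O)OC | starting material
8 | dimethyl 2-[4-(benzyloxy)-3-methoxybenzylidene]malonate | COC(=O)C(=Cc1ccc(OCc2ccccc2)c(OC)c1)C(=O)OC | intermediate
9 | dimethyl (2R,4S)-2-[4-(benzyloxy)-3-methoxyphenyl]-4-{1-[3,4-bis(benzyloxy)phenyl]ethenyl}oxolane-3,3-dicarboxylate | COc1cc([C@H]2OC[C@@H](C(=C)c3ccc(OCc4ccccc4)c(OCc4ccccc4)c3)C2(C(=O)OC)C(=O)OC)ccc1OCc1ccccc1 | intermediate
10 | lithium (2R,4S)-2-[4-(benzyloxy)-3-methoxyphenyl]-4-{1-[3,4-bis(benzyloxy)phenyl]ethenyl}-3-(methoxycarbonyl)oxolane-3-carboxylate, both C3 epimers | [Li+].COc1cc([C@H]2OC[C@@H](C(=C)c3ccc(OCc4ccccc4)c(OCc4ccccc4)c3)C2(C(=O)OC)C(=O)[O-])ccc1OCc1ccccc1 | intermediate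
11 | methyl (2S,4R)-2-[4-(benzyloxy)-3-methoxyphenyl]-4-{1-[3,4-bis(benzyloxy)phenyl]ethenyl}oxolane-3-carboxylate, C3 epimer mixture | COc1cc([C@H]2OC[C@@H](C(=C)c3ccc(OCc4ccccc4)c(OCc4ccccc4)c3)C2C(=O)OC)ccc1OCc1ccccc1 | intermediate
12 | methyl (2S,3S,4R)-2-[4-(benzyloxy)-3-methoxyphenyl]-4-{1-[3,4-bis(benzyloxy)phenyl]ethenyl}oxolane-3-carboxylate | COc1cc([C@H]2OC[C@@H](C(=C)c3ccc(OCc4ccccc4)c(OCc4ccccc4)c3)[C@@H]2C(=O)OC)ccc1OCc1ccccc1 | intermediate
13 | methyl (2S,3S,4S)-2-[4-(benzyloxy)-3-methoxyphenyl]-4-{1-[3,4-bis(benzyloxy)phenyl]-1,2-dihydroxyethyl}oxolane-3-carboxylate, both epimers at the diol carbon | COc1cc([C@H]2OC[C@@H](C(O)(CO)c3ccc(OCc4ccccc4)c(OCc4ccccc4)c3)[C@@H]2C(=O)OC)ccc1OCc1ccccc1 | intermediate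
14 | methyl (2S,3S,4S)-2-[4-(benzyloxy)-3-methoxyphenyl]-4-[3,4-bis(benzyloxy)benzoyl]oxolane-3-carboxylate | COc1cc([C@H]2OC[C@@H](C(=O)c3ccc(OCc4ccccc4)c(OCc4ccccc4)c3)[C@@H]2C(=O)OC)ccc1OCc1ccccc1 | intermediate
15 | methyl (2S,3S,4S)-2-[4-(benzyloxy)-3-methoxyphenyl]-4-{(R)-[3,4-bis(benzyloxy)phenyl](hydroxy)methyl}oxolane-3-carboxylate | COc1cc([C@H]2OC[C@@H]([C@@H](O)c3ccc(OCc4ccccc4)c(OCc4ccccc4)c3)[C@@H]2C(=O)OC)ccc1OCc1ccccc1 | intermediate
16 | (R)-[3,4-bis(benzyloxy)phenyl]{(3S,4R,5S)-5-[4-(benzyloxy)-3-methoxyphenyl]-4-(hydroxymethyl)oxolan-3-yl}methanol | COc1cc([C@H]2OC[C@@H]([C@@H](O)c3ccc(OCc4ccccc4)c(OCc4ccccc4)c3)[C@@H]2CO)ccc1OCc1ccccc1 | intermediate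
17 | 4-{(R)-hydroxy[(3S,4R,5S)-5-(4-hydroxy-3-methoxyphenyl)-4-(hydroxymethyl)oxolan-3-yl]methyl}benzene-1,2-diol | COc1cc([C@H]2OC[C@@H]([C@@H](O)c3ccc(O)c(O)c3)[C@@H]2CO)ccc1O | target

## Step count and least certain steps

Total: 11 steps. Longest linear sequence: 10 steps (steps 1–3 and 5–11, from 1 to 17).

**Step 5 (key step).** The most likely failure is that oxa-Michael addition to the electron-rich arylidene malonate is too slow, so the palladium zwitterion isomerises or oligomerises first. Independently, weak control of the allyl face or of the 2,4-relationship would surface later as low enantiopurity at C2. One mitigating point is that C4 can still be corrected at the keto ester stage, so only C2 has to be right. The fallback changes the acceptor class and sets out from 6. Condensation with 2,2-dimethyl-1,3-dioxane-4,6-dione in EtOH with piperidinium acetate gives the far more electrophilic 5-[4-(benzyloxy)-3-methoxybenzylidene]-2,2-dimethyl-1,3-dioxane-4,6-dione F1. Annulation with 5 under the catalyst of step 5 gives the spiro adduct 1-[4-(benzyloxy)-3-methoxyphenyl]-4-{1-[3,4-bis(benzyloxy)phenyl]ethenyl}-8,8-dimethyl-2,7,9-trioxaspiro[4.5]decane-6,10-dione F2. Heating F2 in MeOH/pyridine opens the dioxanedione with loss of acetone and CO2 and gives 11, so the route is rejoined at 11 and step 6 is skipped.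

**Step 9.** Poor facial selectivity is possible if the catalyst's preference and the bias of the C4 stereocentre are mismatched, or because an α-branched aryl ketone differentiates its two flanks less well than a methyl ketone. The fallback replaces reagent control by separation and recycling and sets out from 14. NaBH4 in MeOH/THF at −40 °C gives 15 together with its C6 epimer methyl (2S,3S,4S)-2-[4-(benzyloxy)-3-methoxyphenyl]-4-{(S)-[3,4-bis(benzyloxy)phenyl](hydroxy)methyl}oxolane-3-carboxylate F3. The two are separated by chromatography, and F3 is oxidised back to 14 with Dess–Martin periodinane and reduced again. The route is rejoined at 15.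

**Step 11.** Over-reduction may occur: once the para-phenols are free, the C6 benzylic hydroxyl or the C2–O1 bond may be hydrogenolysed before the last benzyl ether has gone. The fallback moves the debenzylation ahead of the C6 alcohol and changes the phenol masks; it sets out from 14.
- Hydrogenolysis (H2, Pd/C, EtOAc) at the ketone stage gives the triphenol methyl (2S,3S,4S)-4-(3,4-dihydroxybenzoyl)-2-(4-hydroxy-3-methoxyphenyl)oxolane-3-carboxylate F4.
- TBSCl/imidazole in DMF gives its tris(tert-butyldimethylsilyl) ether F5.
- The reduction of step 9 gives the (R)-carbinol tris(silyl) hydroxy ester F6.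
- i-Bu2AlH in CH2Cl2 reduces the ester to the tris(silyl) diol F7.
- Tetrabutylammonium fluoride buffered with AcOH removes the silyl groups and gives 17, where the route is rejoined.

**Step 3.** The unhindered, strongly electrophilic enal may undergo conjugate addition or anionic oligomerisation under the basic ylide conditions. The fallback uses a carbenoid at low temperature and a separate ring closure; it sets out from 4. Chloromethyllithium, generated in the presence of 4 from ICH2Cl and MeLi·LiBr in THF at −78 °C, adds 1,2. Quenching gives racemic 3-[3,4-bis(benzyloxy)phenyl]-1-chlorobut-3-en-2-ol F8, and K2CO3 in MeOH closes it to 5, where the route is rejoined.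

**Step 6.** At the temperature a hindered quaternary diester needs, chloride attack on a benzyl ether or thermal degradation of the styrene may compete with demethylation. The fallback separates hydrolysis from decarboxylation and sets out from 9. KOH (1 equiv) in MeOH/THF/H2O hydrolyses one ester to the half-acid 2-[4-(benzyloxy)-3-methoxyphenyl]-4-{1-[3,4-bis(benzyloxy)phenyl]ethenyl}-3-(methoxycarbonyl)oxolane-3-carboxylic acid F9. F9 loses CO2 on heating in toluene/pyridine at 110 °C and gives 11, where the route is rejoined.

## Further compounds

F1 | step 5 | 5-[4-(benzyloxy)-3-methoxybenzylidene]-2,2-dimethyl-1,3-dioxane-4,6-dione | COc1cc(C=C2C(=O)OC(C)(C)OC2=O)ccc1OCc1ccccc1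
F2 | step 5 | 1-[4-(benzyloxy)-3-methoxyphenyl]-4-{1-[3,4-bis(benzyloxy)phenyl]ethenyl}-8,8-dimethyl-2,7,9-trioxaspiro[4.5]decane-6,10-dione, 1,4-cis, same absolute sense as 9 | COc1cc([C@H]2OC[C@@H](C(=C)c3ccc(OCc4ccccc4)c(OCc4ccccc4)c3)C23C(=O)OC(C)(C)OC3=O)ccc1OCc1ccccc1
F3 | step 9 | methyl (2S,3S,4S)-2-[4-(benzyloxy)-3-methoxyphenyl]-4-{(S)-[3,4-bis(benzyloxy)phenyl](hydroxy)methyl}oxolane-3-carboxylate | COc1cc([C@H]2OC[C@@H]([C@H](O)c3ccc(OCc4ccccc4)c(OCc4ccccc4)c3)[C@@H]2C(=O)OC)ccc1OCc1ccccc1
F4 | step 11 | methyl (2S,3S,4S)-4-(3,4-dihydroxybenzoyl)-2-(4-hydroxy-3-methoxyphenyl)oxolane-3-carboxylate | COc1cc([C@H]2OC[C@@H](C(=O)c3ccc(O)c(O)c3)[C@@H]2C(=O)OC)ccc1O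
F5 | step 11 | methyl (2S,3S,4S)-4-{3,4-bis[(tert-butyldimethylsilyl)oxy]benzoyl}-2-{4-[(tert-butyldimethylsilyl)oxy]-3-methoxyphenyl}oxolane-3-carboxylate | COc1cc([C@H]2OC[C@@H](C(=O)c3ccc(O[Si](C)(C)C(C)(C)C)c(O[Si](C)(C)C(C)(C)C)c3)[C@@H]2C(=O)OC)ccc1O[Si](C)(C)C(C)(C)C
F6 | step 11 | methyl (2S,3S,4S)-4-{(R)-[3,4-bis((tert-butyldimethylsilyl)oxy)phenyl](hydroxy)methyl}-2-{4-[(tert-butyldimethylsilyl)oxy]-3-methoxyphenyl}oxolane-3-carboxylate | COc1cc([C@H]2OC[C@@H]([C@@H](O)c3ccc(O[Si](C)(C)C(C)(C)C)c(O[Si](C)(C)C(C)(C)C)c3)[C@@H]2C(=O)OC)ccc1O[Si](C)(C)C(C)(C)C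
F7 | step 11 | (R)-[3,4-bis((tert-butyldimethylsilyl)oxy)phenyl]{(3S,4R,5S)-5-[4-((tert-butyldimethylsilyl)oxy)-3-methoxyphenyl]-4-(hydroxymethyl)oxolan-3-yl}methanol | COc1cc([C@H]2OC[C@@H]([C@@H](O)c3ccc(O[Si](C)(C)C(C)(C)C)c(O[Si](C)(C)C(C)(C)C)c3)[C@@H]2CO)ccc1O[Si](C)(C)C(C)(C)C
F8 | step 3 | racemic 3-[3,4-bis(benzyloxy)phenyl]-1-chlorobut-3-en-2-ol | C=C(C(O)CCl)c1ccc(OCc2ccccc2)c(OCc2ccccc2)c1
F9 | step 6 | 2-[4-(benzyloxy)-3-methoxyphenyl]-4-{1-[3,4-bis(benzyloxy)phenyl]ethenyl}-3-(methoxycarbonyl)oxolane-3-carboxylic acid, 2,4-cis as in 9, both C3 epimers | COc1cc([C@H]2OC[C@@H](C(=C)c3ccc(OCc4ccccc4)c(OCc4ccccc4)c3)C2(C(=O)OC)C(=O)O)ccc1OCc1ccccc1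
A1 | alternative 1 | [3,4-bis(benzyloxy)phenyl]{(3S,4R,5S)-5-[4-(benzyloxy)-3-methoxyphenyl]-4-[(benzyloxy)methyl]oxolan-3-yl}methanol, both epimers at the carbinol carbon | COc1cc([C@H]2OC[C@@H](C(O)c3ccc(OCc4ccccc4)c(OCc4ccccc4)c3)[C@@H]2COCc2ccccc2)ccc1OCc1ccccc1
A2 | alternative 1 | 1,3-dioxoisoindolin-2-yl 2-{[anti-1-(4-(benzyloxy)-3-methoxyphenyl)-2-((benzyloxy)methyl)-4-(3,4-bis(benzyloxy)phenyl)but-3-en-1-yl]oxy}acetate, (E)-alkene | COc1cc([C@@H](OCC(=O)ON2C(=O)c3ccccc3C2=O)[C@@H](COCc2ccccc2)/C=C/c2ccc(OCc3ccccc3)c(OCc3ccccc3)c2)ccc1OCc1ccccc1
A3 | alternative 2 | methyl 2-aryl-4-[aryl(silyloxy)methyl]-4,5-dihydrofuran-3-carboxylate with four tert-butyldimethylsilyl ethers | COc1cc(C2=C(C(=O)OC)[C@H]([C@@H](O[Si](C)(C)C(C)(C)C)c3ccc(O[Si](C)(C)C(C)(C)C)c(O[Si](C)(C)C(C)(C)C)c3)CO2)ccc1O[Si](C)(C)C(C)(C)C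
A4 | alternative 2 | homopropargylic alcohol: 2-[aryl(silyloxy)methyl]-4-arylbut-3-yn-1-ol with four tert-butyldimethylsilyl ethers | COc1cc(C#C[C@H]([C@@H](O[Si](C)(C)C(C)(C)C)c2ccc(O[Si](C)(C)C(C)(C)C)c(O[Si](C)(C)C(C)(C)C)c2)CO)ccc1O[Si](C)(C)C(C)(C)C
A5 | alternative 3 | 2,3-trans-3,4-trans tetrahydrofuran with free guaiacol and hydroxymethyl, silylated carbinol and benzylated catechol | COc1cc([C@H]2OC[C@@H]([C@@H](O[Si](C)(C)C(C)(C)C)c3ccc(OCc4ccccc4)c(OCc4ccccc4)c3)[C@@H]2CO)ccc1O
A6 | alternative 3 | seco-lignan diol: 2-(4-hydroxy-3-methoxybenzyl)-3-{[3,4-bis(benzyloxy)phenyl][(tert-butyldimethylsilyl)oxy]methyl}butane-1,4-diol | COc1cc(C[C@@H](CO)[C@@H](CO)[C@@H](O[Si](C)(C)C(C)(C)C)c2ccc(OCc3ccccc3)c(OCc3ccccc3)c2)ccc1O
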